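**Retrosynthetic overview**

- The strategy rests on ring A: O1 sits on C8a para to the C6 hydroxyl, oxygens on C5 and C7 flank C6, and only C8 carries hydrogen. This hydroquinone monoether pattern is what a chromium alkoxycarbene (C8a–O1), a 2-methoxyvinyl group (C8, C7), one CO (C6) and an ynol ether (C5, C4a) assemble.
- Key disconnection: C8a–C4a, C5–C6 and C6–C7. The carbene alkoxy group is the C2 oxygen and the alkyne is tethered through C2–C3–C4, so ring C closes first (alkyne insertion) and ring A second (electrocyclisation) in one operation.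
- Tether: C4–C4a by ethoxyacetylide addition to an α-methoxy aldehyde; C2–C3 with both stereocentres by an auxiliary-controlled anti glycolate aldol on 2,3-bis(benzyloxy)-4-methoxybenzaldehyde.
- Carbene: acyl chromate from Cr(CO)6 and (E)-3-methoxyacryloyl chloride, O-acetylation, then exchange with the free benzylic alcohol.
- End game: benzylation of the C6 phenol, desilylation and oxidation at C4, then BCl3 cleavage of the benzyl ethers and the chelated C5 ethyl ether.

Key step: step 13

Assumption: the anti glycolate aldol is taken to run through the open transition state in which the TiCl4-bound aldehyde adds to the face of the sulfur-chelated (Z)-enolate away from the benzyl group, which gives the (2R,3R)-adduct from the (S)-auxiliary; should the sense prove opposite, the (R)-auxiliary would be used with no other change.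
Remark: metal alkoxides, carboxylates and borates that are only protonated in the aqueous work-up are treated as the product and not listed separately.

**Route**

Step 1
Reactants: 1 2,3-dihydroxy-4-methoxybenzaldehyde
Product: 2 2,3-bis(benzyloxy)-4-methoxybenzaldehyde
Conditions: BnBr (2.5 equiv), K2CO3, DMF, 60 °C
Reagents that add atoms: benzyl bromide BrCc1ccccc1
Why: Williamson etherification of both phenols (warm DMF is needed for the hydrogen-bonded 2-hydroxyl) masks the catechol as benzyl ethers that should survive every later step and leave together at the end.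

Step 2
Reactants: 3 (S)-4-benzyl-1,3-oxazolidine-2-thione; 4 methoxyacetyl chloride
Product: 5 (S)-4-benzyl-3-(methoxyacetyl)-1,3-oxazolidine-2-thione
Conditions: Et3N, CH2Cl2, 0 °C
Reagents that add atoms: none
Why: N-acylation of the oxazolidinethione by the acid chloride gives the glycolate imide required for the auxiliary-controlled aldol.

Step 3
Reactants: 5 (S)-4-benzyl-3-(methoxyacetyl)-1,3-oxazolidine-2-thione; 2 2,3-bis(benzyloxy)-4-methoxybenzaldehyde
Product: 7 (S)-4-benzyl-3-[(2R,3R)-3-[2,3-bis(benzyloxy)-4-methoxyphenyl]-3-hydroxy-2-methoxypropanoyl]-1,3-oxazolidine-2-thione, via trichlorotitanium (Z)-enolate 6 (not isolated)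
Conditions: TiCl4 (1.05 equiv), i-Pr2NEt (1.1 equiv), CH2Cl2, −78 °C; then 2 premixed with TiCl4 (2.5 equiv), −78 °C; aq. NH4Cl at −78 °C
Reagents that add atoms: none
Why: In this titanium-mediated anti glycolate aldol of an N-glycolyl oxazolidinethione the sulfur-chelated (Z)-enolate 6 should add through an open transition state to the TiCl4-activated aldehyde on the face away from the benzyl group, so the auxiliary sets the methoxy-bearing carbon (future C3, R) and the anti preference of the open transition state sets the carbinol carbon (future C2, R), the cold quench keeping the chelated 2-benzyl ether and the electron-rich benzylic alkoxide intact.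

Step 4
Reactants: 7 anti aldol adduct
Product: 8 (S)-4-benzyl-3-[(2R,3R)-3-[2,3-bis(benzyloxy)-4-methoxyphenyl]-2-methoxy-3-(triethylsilyloxy)propanoyl]-1,3-oxazolidine-2-thione
Conditions: Et3SiOTf, 2,6-lutidine, CH2Cl2, −78 → 0 °C
Reagents that add atoms: triethylsilyl trifluoromethanesulfonate CC[Si](CC)(CC)OS(=O)(=O)C(F)(F)F
Why: Silylation with the triflate and a hindered pyridine base protects the benzylic alcohol without retro-aldol, and triethylsilyl is chosen because it can later be removed beside a tert-butyldimethylsilyl ether.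

Step 5
Reactants: 8 triethylsilyl-protected aldol adduct
Product: 9 (2R,3R)-3-[2,3-bis(benzyloxy)-4-methoxyphenyl]-2-methoxy-3-(triethylsilyloxy)propanal
Conditions: i-Bu2AlH (2 equiv), CH2Cl2, −78 °C; aq. Rochelle salt; used at once
Reagents that add atoms: none
Why: N-acyl oxazolidinethiones are reduced by i-Bu2AlH to a tetrahedral aluminium adduct that collapses to the aldehyde only on work-up, so over-reduction is avoided, the auxiliary is released and the α-methoxy centre is not disturbed at −78 °C.

Step 6
Reactants: 9 α-methoxy aldehyde; 10 ethoxyacetylene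
Product: 12 (1R,2S,3RS)-1-[2,3-bis(benzyloxy)-4-methoxyphenyl]-5-ethoxy-2-methoxy-1-(triethylsilyloxy)pent-4-yn-3-ol, via lithium ethoxyacetylide 11 (not isolated)
Conditions: 10 (2 equiv), n-BuLi (1.9 equiv), THF, −78 °C; then 9, −78 °C; H2O
Reagents that add atoms: none
Why: 1,2-addition of the lithium acetylide to the aldehyde forms the C4–C4a bond (chroman numbering), and the new carbinol centre needs no control because both epimers converge on the C4 ketone in step 16 (the 2S descriptor only reflects changed priorities).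

Step 7
Reactants: 12 propargylic alcohol
Product: 13 (1R,2S,3RS)-1-[2,3-bis(benzyloxy)-4-methoxyphenyl]-3-(tert-butyldimethylsilyloxy)-5-ethoxy-2-methoxy-1-(triethylsilyloxy)pent-4-yne
Conditions: t-BuMe2SiCl, imidazole, DMAP (cat.), DMF, rt
Reagents that add atoms: tert-butyldimethylsilyl chloride CC(C)(C)[Si](C)(C)Cl
Why: Imidazole-mediated silylation of the unhindered propargylic alcohol runs under basic conditions that the acid-sensitive ynol ether tolerates.

Step 8
Reactants: 13 bis-silyl ether
Product: 14 (1R,2R,3RS)-1-[2,3-bis(benzyloxy)-4-methoxyphenyl]-3-(tert-butyldimethylsilyloxy)-5-ethoxy-2-methoxypent-4-yn-1-ol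
Conditions: Bu4NF (1.2 equiv), AcOH (1.2 equiv), THF, 0 °C
Reagents that add atoms: none
Why: Fluoride should cleave the triethylsilyl ether much faster than the tert-butyldimethylsilyl ether, while the acetic acid buffer suppresses alkoxide-driven 1,3-silyl migration and is too weak to hydrate the ynol ether at 0 °C.

Step 9
Reactants: 15 methyl (E)-3-methoxyacrylate
Product: 16 (E)-3-methoxyacrylic acid
Conditions: NaOH (2 M aq.), 60 °C; then HCl to pH 2, 0 °C
Reagents that add atoms: sodium hydroxide [Na+].[OH-]
Why: Saponification of this vinylogous carbonate ester is a known preparation of the acid and leaves the E double bond intact.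

Step 10
Reactants: 16 (E)-3-methoxyacrylic acid
Product: 17 (E)-3-methoxyacryloyl chloride
Conditions: (COCl)2, DMF (cat.), CH2Cl2, 0 °C → rt; distilled and used at once
Reagents that add atoms: oxalyl chloride ClC(=O)C(Cl)=O
Why: Vilsmeier-catalysed chlorination of the acid gives the known acid chloride without touching the enol ether.

Step 11
Reactants: 18 hexacarbonylchromium Cr(CO)6; 17 (E)-3-methoxyacryloyl chloride
Product: 21 tetramethylammonium pentacarbonyl[(E)-3-methoxy-1-oxidoprop-2-enylidene]chromate, via disodium pentacarbonylchromate 19 (not isolated), via sodium acylchromate 20 (not isolated)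
Conditions: sodium naphthalenide NaC10H8 (2.1 equiv), THF, −78 → 0 °C; then 17, −78 °C; then Me4NBr, H2O
Reagents that add atoms: tetramethylammonium bromide C[N+](C)(C)C.[Br-]
Why: Reduction of Cr(CO)6 to the pentacarbonylchromate dianion and its acylation by an acid chloride is the known halide-based entry to acyl chromates, it fixes the E geometry and avoids the unstable (E)-2-methoxyvinyllithium, and cation exchange gives the storable tetramethylammonium salt.

Step 12
Reactants: 21 tetramethylammonium acyl chromate; 14 benzylic alcohol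
Product: 23 pentacarbonyl[(E)-1-{[(1R,2R,3RS)-1-[2,3-bis(benzyloxy)-4-methoxyphenyl]-3-(tert-butyldimethylsilyloxy)-5-ethoxy-2-methoxypent-4-yn-1-yl]oxy}-3-methoxyprop-2-en-1-ylidene]chromium, via acetoxycarbene complex 22 (not isolated)
Conditions: 21 (2 equiv), AcBr (2 equiv), CH2Cl2, −40 °C; then 14, 2,6-di-tert-butyl-4-methylpyridine, −40 → −10 °C; cold filtration through silica; used at once
Reagents that add atoms: none
Why: O-acetylation of the acylate gives an electrophilic acyloxycarbene that undergoes addition–elimination with the alcohol at the carbene carbon (the established way to alkoxycarbene complexes of secondary alcohols), and because the C–O bond of 14 is not broken the benzylic configuration is retained.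

Step 13
Reactants: 23 chromium carbene complex with tethered ynol ether
Product: 25 (2R,3R,4RS)-2-[2,3-bis(benzyloxy)-4-methoxyphenyl]-4-(tert-butyldimethylsilyloxy)-5-ethoxy-3,7-dimethoxychroman-6-ol, via tricarbonylchromium arene complex 24 (not isolated)
Conditions: THF (0.01 M), 55 °C, Ar; then air, rt
Reagents that add atoms: none
Why: Proposed new method: warming 23 should let the tethered ynol ether insert into the Cr=C bond (after loss of one CO, or by direct polar addition of the electron-rich alkyne), its nucleophilic carbon C4a bonding to the carbene carbon C8a so that ring C closes by a 6-exo-dig attack and chromium moves to C5 as an ethoxy(dienyl)carbene. Insertion of CO then forms C5–C6 as a dienylketene, 6π electrocyclisation onto the methoxy-bearing vinyl terminus forms C6–C7 and closes ring A, and tautomerisation gives the phenol as its Cr(CO)3 complex 24, from which air releases 25. The closest known reaction type is the intramolecular Dötz benzannulation of aryl(alkoxy)carbene chromium complexes that carry the alkyne on the carbene oxygen, together with the thermal benzannulation of alkoxy(dienyl)carbene complexes; the pairing of a 2-methoxyvinyl carbene with a tethered ynol ether has not been shown. No stereocentre is created: the C2–O and C3–O bonds are not touched, and C4 is carried as an epimer mixture that step 16 removes. Regiochemistry is secured by the three-carbon C2–C3–C4 tether, which can only deliver C4a to C8a, and is matched by the polarity of the ynol ether. The selectivity that must be won is CO insertion over CO-free five-ring closure, which the alkenyl (not aryl) carbene, chromium, THF and high dilution favour, while the E geometry keeps the methoxy group outside the cyclising triene.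

Step 14
Reactants: 25 chroman-6-ol
Product: 26 (2R,3R,4RS)-6-(benzyloxy)-2-[2,3-bis(benzyloxy)-4-methoxyphenyl]-4-(tert-butyldimethylsilyloxy)-5-ethoxy-3,7-dimethoxychromane
Conditions: BnBr, Cs2CO3, DMF (degassed), rt
Reagents that add atoms: benzyl bromide BrCc1ccccc1
Why: Williamson benzylation caps the air-sensitive hydroquinone monoether phenol so that it cannot be oxidised to a quinone in step 16.

Step 15
Reactants: 26 silyl-protected chromane
Product: 27 (2R,3S,4RS)-6-(benzyloxy)-2-[2,3-bis(benzyloxy)-4-methoxyphenyl]-5-ethoxy-3,7-dimethoxychroman-4-ol (3S reflects changed priorities only)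
Conditions: Bu4NF, THF, 0 °C → rt
Reagents that add atoms: none
Why: Fluoride removes the silyl ether under non-acidic conditions, which is required because the C4–O bond is benzylic to the trioxygenated ring A and would ionise with acid.

Step 16
Reactants: 27 chroman-4-ol
Product: 28 (2R,3R)-6-(benzyloxy)-2-[2,3-bis(benzyloxy)-4-methoxyphenyl]-5-ethoxy-3,7-dimethoxychroman-4-one
Conditions: Dess–Martin periodinane, pyridine, CH2Cl2, 0 °C → rt
Reagents that add atoms: none
Why: Dess–Martin oxidation converts both C4 epimers into the one ketone under buffered conditions free of strong base, so C3 next to the new carbonyl should not epimerise and the ring oxygen should not be lost by β-elimination.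

Step 17
Reactants: 28 protected flavanonol
Product: 29 (2R,3R)-2-(2,3-dihydroxy-4-methoxyphenyl)-5,6-dihydroxy-3,7-dimethoxychroman-4-one (CNP0075602.1)
Conditions: BCl3 (10 equiv), pentamethylbenzene (10 equiv), CH2Cl2, −78 °C → rt; MeOH, then H2O
Reagents that add atoms: none
Why: BCl3 with pentamethylbenzene as benzyl-cation scavenger cleaves the three aryl benzyl ethers, and boron chelation between the C4 carbonyl and the peri C5 oxygen should direct chloride dealkylation to the 5-ethyl ether alone, leaving the three methyl ethers.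

**Compound list**

1 | 2,3-dihydroxy-4-methoxybenzaldehyde | COc1ccc(C=O)c(O)c1O | starting material
2 | 2,3-bis(benzyloxy)-4-methoxybenzaldehyde | COc1ccc(C=O)c(OCc2ccccc2)c1OCc1ccccc1 | intermediate
3 | (S)-4-benzyl-1,3-oxazolidine-2-thione | S=C1N[C@@H](Cc2ccccc2)CO1 | starting material
4 | methoxyacetyl chloride | COCC(=O)Cl | starting material
5 | (S)-4-benzyl-3-(methoxyacetyl)-1,3-oxazolidine-2-thione | COCC(=O)N1C(=S)OC[C@@H]1Cc1ccccc1 | intermediate
6 | trichlorotitanium (Z)-enolate of 5, Cl3Ti–O–C(=CH–OMe)–N(auxiliary) | CO/C=C(\O[Ti](Cl)(Cl)Cl)N1C(=S)OC[C@@H]1Cc1ccccc1 | intermediate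
7 | (S)-4-benzyl-3-[(2R,3R)-3-[2,3-bis(benzyloxy)-4-methoxyphenyl]-3-hydroxy-2-methoxypropanoyl]-1,3-oxazolidine-2-thione | COc1ccc([C@@H](O)[C@@H](OC)C(=O)N2C(=S)OC[C@@H]2Cc2ccccc2)c(OCc2ccccc2)c1OCc1ccccc1 | intermediate
8 | (S)-4-benzyl-3-[(2R,3R)-3-[2,3-bis(benzyloxy)-4-methoxyphenyl]-2-methoxy-3-(triethylsilyloxy)propanoyl]-1,3-oxazolidine-2-thione | COc1ccc([C@@H](O[Si](CC)(CC)CC)[C@@H](OC)C(=O)N2C(=S)OC[C@@H]2Cc2ccccc2)c(OCc2ccccc2)c1OCc1ccccc1 | intermediate
9 | (2R,3R)-3-[2,3-bis(benzyloxy)-4-methoxyphenyl]-2-methoxy-3-(triethylsilyloxy)propanal | COc1ccc([C@@H](O[Si](CC)(CC)CC)[C@@H](OC)C=O)c(OCc2ccccc2)c1OCc1ccccc1 | intermediate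
10 | ethoxyacetylene | CCOC#C | starting material
11 | lithium ethoxyacetylide LiC≡COEt | [Li]C#COCC | intermediate
12 | (1R,2S,3RS)-1-[2,3-bis(benzyloxy)-4-methoxyphenyl]-5-ethoxy-2-methoxy-1-(triethylsilyloxy)pent-4-yn-3-ol | COc1ccc([C@@H](O[Si](CC)(CC)CC)[C@@H](OC)C(O)C#COCC)c(OCc2ccccc2)c1OCc1ccccc1 | intermediate
13 | (1R,2S,3RS)-1-[2,3-bis(benzyloxy)-4-methoxyphenyl]-3-(tert-butyldimethylsilyloxy)-5-ethoxy-2-methoxy-1-(triethylsilyloxy)pent-4-yne | COc1ccc([C@@H](O[Si](CC)(CC)CC)[C@@H](OC)C(O[Si](C)(C)C(C)(C)C)C#COCC)c(OCc2ccccc2)c1OCc1ccccc1 | intermediate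
14 | (1R,2R,3RS)-1-[2,3-bis(benzyloxy)-4-methoxyphenyl]-3-(tert-butyldimethylsilyloxy)-5-ethoxy-2-methoxypent-4-yn-1-ol | COc1ccc([C@@H](O)[C@@H](OC)C(O[Si](C)(C)C(C)(C)C)C#COCC)c(OCc2ccccc2)c1OCc1ccccc1 | intermediate
15 | methyl (E)-3-methoxyacrylate | CO/C=C/C(=O)OC | starting material
16 | (E)-3-methoxyacrylic acid | CO/C=C/C(=O)O | intermediate
17 | (E)-3-methoxyacryloyl chloride | CO/C=C/C(=O)Cl | intermediate
18 | hexacarbonylchromium Cr(CO)6 | O=C=[Cr](=C=O)(=C=O)(=C=O)(=C=O)=C=O | starting material
19 | disodium pentacarbonylchromate Na2[Cr(CO)5] | [Na+].[Na+].O=C=[Cr-2](=C=O)(=C=O)(=C=O)=C=O | intermediate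
20 | sodium pentacarbonyl[(E)-3-methoxy-1-oxidoprop-2-enylidene]chromate Na[(CO)5Cr=C(O)CH=CHOMe] | [Na+].[O-]C(/C=C/OC)=[Cr](=C=O)(=C=O)(=C=O)(=C=O)=C=O | intermediate
21 | tetramethylammonium pentacarbonyl[(E)-3-methoxy-1-oxidoprop-2-enylidene]chromate Me4N[(CO)5Cr=C(O)CH=CHOMe] | C[N+](C)(C)C.[O-]C(/C=C/OC)=[Cr](=C=O)(=C=O)(=C=O)(=C=O)=C=O | intermediate
22 | pentacarbonyl[(E)-1-acetoxy-3-methoxyprop-2-enylidene]chromium (CO)5Cr=C(OAc)CH=CHOMe | CC(=O)OC(/C=C/OC)=[Cr](=C=O)(=C=O)(=C=O)(=C=O)=C=O | intermediate
23 | pentacarbonylchromium (E)-2-methoxyvinyl carbene complex of alcohol 14, (CO)5Cr=C(OR)CH=CHOMe with R = the (1R,2R,3RS)-pent-4-ynyl group of 14 | O=C=[Cr](=C=O)(=C=O)(=C=O)(=C=O)=C(/C=C/OC)O[C@H](c1ccc(OC)c(OCc2ccccc2)c1OCc1ccccc1)[C@@H](OC)C(O[Si](C)(C)C(C)(C)C)C#COCC | intermediate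
24 | tricarbonylchromium complex of 25, Cr(CO)3 bound η6 to ring A (written as two parts) | COc1ccc([C@H]2Oc3cc(OC)c(O)c(OCC)c3C(O[Si](C)(C)C(C)(C)C)[C@@H]2OC)c(OCc2ccccc2)c1OCc1ccccc1.O=C=[Cr](=C=O)=C=O | intermediate
25 | (2R,3R,4RS)-2-[2,3-bis(benzyloxy)-4-methoxyphenyl]-4-(tert-butyldimethylsilyloxy)-5-ethoxy-3,7-dimethoxychroman-6-ol | COc1ccc([C@H]2Oc3cc(OC)c(O)c(OCC)c3C(O[Si](C)(C)C(C)(C)C)[C@@H]2OC)c(OCc2ccccc2)c1OCc1ccccc1 | intermediate
26 | (2R,3R,4RS)-6-(benzyloxy)-2-[2,3-bis(benzyloxy)-4-methoxyphenyl]-4-(tert-butyldimethylsilyloxy)-5-ethoxy-3,7-dimethoxychromane | COc1ccc([C@H]2Oc3cc(OC)c(OCc4ccccc4)c(OCC)c3C(O[Si](C)(C)C(C)(C)C)[C@@H]2OC)c(OCc2ccccc2)c1OCc1ccccc1 | intermediate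
27 | (2R,3S,4RS)-6-(benzyloxy)-2-[2,3-bis(benzyloxy)-4-methoxyphenyl]-5-ethoxy-3,7-dimethoxychroman-4-ol | COc1ccc([C@H]2Oc3cc(OC)c(OCc4ccccc4)c(OCC)c3C(O)[C@@H]2OC)c(OCc2ccccc2)c1OCc1ccccc1 | intermediate
28 | (2R,3R)-6-(benzyloxy)-2-[2,3-bis(benzyloxy)-4-methoxyphenyl]-5-ethoxy-3,7-dimethoxychroman-4-one | COc1ccc([C@H]2Oc3cc(OC)c(OCc4ccccc4)c(OCC)c3C(=O)[C@@H]2OC)c(OCc2ccccc2)c1OCc1ccccc1 | intermediate
29 | (2R,3R)-2-(2,3-dihydroxy-4-methoxyphenyl)-5,6-dihydroxy-3,7-dimethoxychroman-4-one | COc1ccc([C@H]2Oc3cc(OC)c(O)c(O)c3C(=O)[C@@H]2OC)c(O)c1O | target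

**Step count**

Total: 17 steps. Longest linear sequence: 13 steps (steps 1, 3–8, 12–17).

**Steps most likely to fail, with fallbacks**

Step 13 (proposed new method). The ynol ether may insert without CO uptake and close a five-membered ring, the ethoxy(dienyl)carbene formed after insertion may not take up CO, or the electron-rich benzylic C2–O bond of the carbene complex may ionise and erode the C2 configuration. The fallback uses known chalcone-epoxide chemistry, sets out from aldehyde 2 and returns at target 29.
Commercial 1-(6-hydroxy-2,3,4-trimethoxyphenyl)ethanone is protected with chloromethyl methyl ether and i-Pr2NEt to give 1-[2,3,4-trimethoxy-6-(methoxymethoxy)phenyl]ethanone F1. Claisen–Schmidt condensation of F1 with 2 (KOH, EtOH) gives the (E)-chalcone F2. Juliá–Colonna epoxidation (poly-L-leucine, urea–H2O2, DBU, THF) gives the (αR,βS)-epoxy ketone F3. HCl in MeOH removes the acetal, and the freed phenol opens the epoxide at the benzylic carbon with inversion to give the (2R,3R)-trans-dihydroflavonol F4. MeI and Ag2O methylate the C3 hydroxyl to give the 3-O-methyl ether F5. BCl3 with pentamethylbenzene removes the benzyl ethers and the chelated C5 methyl ether to give the 5-hydroxy-6,7-dimethoxy compound F6. One equivalent of BBr3 at low temperature then cleaves the C6 methyl ether, which is flanked by two oxygens and twisted out of the ring plane, to give 29.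

Step 12. The donor-stabilised acetoxycarbene 22 may react too slowly with the hindered secondary alcohol, the alcohol may add at the β-carbon with loss of methoxide, or acetic acid may add to the ynol ether. The fallback attaches the alcohol to a more electrophilic alkynylcarbene and builds the methoxyvinyl unit afterwards; it sets out from 14 and 18 and returns at 23.
Compound 18 and commercial lithium (trimethylsilyl)acetylide, followed by Me4NBr, give the tetramethylammonium alkynyl acylate F7. Acetyl bromide at −40 °C gives the acetoxy(alkynyl)carbene complex F8, which is exchanged with 14 (an established transformation for alkynylcarbene complexes of secondary alcohols) to give the alkynylcarbene complex F9. Conjugate addition of methanol (catalytic NaOMe, THF/MeOH, −20 °C) with loss of the silyl group then gives 23; any Z isomer formed alongside converges in step 13.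

Step 17. Dealkylation of the C5 ethyl ether may stay incomplete, or boron bound to the freed C6 or C3′ oxygen may also cleave the neighbouring C7 or C4′ methyl ether. The fallback separates the two deprotections; it sets out from 28 and returns at 29.
Hydrogenolysis (H2, Pd/C, EtOAc) removes the three benzyl ethers without touching any alkyl ether and gives the 5-O-ethyl tetraphenol F10. MgI2 etherate in THF at 50 °C then cleaves only the ether chelated to the C4 carbonyl to give 29.

**Further compounds**

F1 | step 13 | 1-[2,3,4-trimethoxy-6-(methoxymethoxy)phenyl]ethanone | CC(=O)c1c(OCOC)cc(OC)c(OC)c1OC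
F2 | step 13 | (E)-3-[2,3-bis(benzyloxy)-4-methoxyphenyl]-1-[2,3,4-trimethoxy-6-(methoxymethoxy)phenyl]prop-2-en-1-one | COCOc1cc(OC)c(OC)c(OC)c1C(=O)/C=C/c1ccc(OC)c(OCc2ccccc2)c1OCc1ccccc1
F3 | step 13 | [(2R,3S)-3-[2,3-bis(benzyloxy)-4-methoxyphenyl]oxiran-2-yl][2,3,4-trimethoxy-6-(methoxymethoxy)phenyl]methanone | COCOc1cc(OC)c(OC)c(OC)c1C(=O)[C@@H]1O[C@H]1c1ccc(OC)c(OCc2ccccc2)c1OCc1ccccc1
F4 | step 13 | (2R,3R)-2-[2,3-bis(benzyloxy)-4-methoxyphenyl]-3-hydroxy-5,6,7-trimethoxychroman-4-one | COc1ccc([C@H]2Oc3cc(OC)c(OC)c(OC)c3C(=O)[C@@H]2O)c(OCc2ccccc2)c1OCc1ccccc1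
F5 | step 13 | (2R,3R)-2-[2,3-bis(benzyloxy)-4-methoxyphenyl]-3,5,6,7-tetramethoxychroman-4-one | COc1ccc([C@H]2Oc3cc(OC)c(OC)c(OC)c3C(=O)[C@@H]2OC)c(OCc2ccccc2)c1OCc1ccccc1
F6 | step 13 | (2R,3R)-2-(2,3-dihydroxy-4-methoxyphenyl)-5-hydroxy-3,6,7-trimethoxychroman-4-one | COc1ccc([C@H]2Oc3cc(OC)c(OC)c(O)c3C(=O)[C@@H]2OC)c(O)c1O
F7 | step 12 | tetramethylammonium pentacarbonyl[1-oxido-3-(trimethylsilyl)prop-2-ynylidene]chromate | C[N+](C)(C)C.[O-]C(C#C[Si](C)(C)C)=[Cr](=C=O)(=C=O)(=C=O)(=C=O)=C=O
F8 | step 12 | pentacarbonyl[1-acetoxy-3-(trimethylsilyl)prop-2-ynylidene]chromium | CC(=O)OC(C#C[Si](C)(C)C)=[Cr](=C=O)(=C=O)(=C=O)(=C=O)=C=O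
F9 | step 12 | pentacarbonylchromium (trimethylsilyl)ethynyl carbene complex of alcohol 14 | O=C=[Cr](=C=O)(=C=O)(=C=O)(=C=O)=C(C#C[Si](C)(C)C)O[C@H](c1ccc(OC)c(OCc2ccccc2)c1OCc1ccccc1)[C@@H](OC)C(O[Si](C)(C)C(C)(C)C)C#COCC
F10 | step 17 | (2R,3R)-2-(2,3-dihydroxy-4-methoxyphenyl)-5-ethoxy-6-hydroxy-3,7-dimethoxychroman-4-one | COc1ccc([C@H]2Oc3cc(OC)c(O)c(OCC)c3C(=O)[C@@H]2OC)c(O)c1O
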